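**Retrosynthetic overview**

- Feature: C1–C2–C3–C4 and the bridging O are a 2-methylfuran unit. In ring A (C1–C5, C10) the quaternary C10 carries C9 exo and C5 carries C6 endo, as if the central carbon C9 of a C10–C9–C5 oxyallyl bridge had been pushed out onto C10.
- Late disconnections: ring B by C8=C9 ring-closing metathesis; C6–C7 by anti γ-isopropylallylboration of the C6 aldehyde; C9 vinyl from the C9 acetyl group; anisoate installed before ring closure.
- Key disconnection: exo-acetyl 7-oxanorbornene from an α-bromo 8-oxabicyclo[3.2.1]octenone and MeLi (C5 shifts from C9 to C10).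
- Cycloadduct from 2-methylfuran and the bromo-oxyallyl cation of 1-(benzyloxy)-4,4-dibromopentan-3-one, made from 1,1-dibromoethyllithium and 3-(benzyloxy)propanal.
- Ring order: oxabicyclo[3.2.1]octenone (step 3), contraction to ring A with its oxygen bridge (step 5), ring B (step 13).

Key step: step 5

Remark 1 (numbering): target numbering is used throughout (C1 O–CH bridgehead, C4 O–C(CH3) bridgehead, C5 fusion CH, C6 ester CH, C7 CH–iPr, C10 quaternary C–CH3); exo = face of the oxygen bridge, endo = face of the C2–C3 bridge.

Remark 2 (stereochemical demand of the key step): the shift inverts C10 and retains C5, so exo C9/endo CH3/endo C6 can only come from the cycloadduct with Br on the oxygen-bridge face (axial in the chair of the oxanone ring) and CH3 and CH2OBn equatorial; C10–Br is antiperiplanar to C9–C5 only in the boat form of the alkoxide, not in the chair.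

Remark 3 (assumptions): 3-(benzyloxy)propanal and (E)-4-methylpent-2-ene are taken as purchasable; the carbon delivered by MeLi is a handle only (it leaves as ethylene in step 13) and C8 comes from the allylboronate.

**Route**

Step 1
Reactants: 1 1,1-dibromoethane; 2 3-(benzyloxy)propanal
Product: 4 rac-1-(benzyloxy)-4,4-dibromopentan-3-ol, via 1,1-dibromoethyllithium 3 (not isolated)
Conditions: LiN(iPr)2, THF/Et2O, −100 °C; then 2, −100 to −78 °C; AcOH quench at −78 °C
Reagents that add atoms: 1,1-dibromoethane (1), CC(Br)Br
Why: Deprotonation of the gem-dibromide gives lithium carbenoid 3, which adds to the aldehyde at −100 °C (carbenoid 1,2-addition); both bromines are thereby fixed on the methyl-bearing carbon, which bromination of 1-(benzyloxy)pentan-3-one with its two α-CH2 groups could not secure, and the racemic carbinol centre is erased in step 2.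

Step 2
Reactants: 4 rac-1-(benzyloxy)-4,4-dibromopentan-3-ol
Product: 5 1-(benzyloxy)-4,4-dibromopentan-3-one
Conditions: Dess–Martin periodinane, NaHCO3, CH2Cl2, 0 °C to rt
Reagents that add atoms: none
Why: Dess–Martin oxidation of a secondary alcohol under buffered, non-basic conditions, which spares the base-sensitive β-benzyloxy α,α-dibromo ketone.

Step 3
Reactants: 5 1-(benzyloxy)-4,4-dibromopentan-3-one; 6 2-methylfuran
Product: 8 racemic 2-[(benzyloxy)methyl]-4-bromo-1,4-dimethyl-8-oxabicyclo[3.2.1]oct-6-en-3-one (1S*,2R*,4R*,5R*; Br axial; CH3 and CH2OBn equatorial), via bromo-oxyallyl cation 7 (not isolated)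
Conditions: Et3N (2 equiv), 6 (5 equiv), CF3CH2OH, 0 °C to rt; chromatography
Reagents that add atoms: 2-methylfuran (6), Cc1ccco1
Why: Base-induced ionisation of the α,α-dibromo ketone enol gives cation 7, which undergoes (4+3) cycloaddition with the furan; the fully substituted C(Br)CH3 terminus should bond to the unsubstituted furan α-carbon (two fully substituted carbons are not joined), and the W-type cation (CH3 and CH2OBn cis to O, Br inside) reacting through the compact transition state should place both carbon substituents equatorial and bromine axial, setting all four centres relative to one another.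

Step 4
Reactants: 8 racemic cycloadduct
Product: 9 (1S,2R,4R,5R)-2-[(benzyloxy)methyl]-4-bromo-1,4-dimethyl-8-oxabicyclo[3.2.1]oct-6-en-3-one (target numbering 1R,4S,5R,10R)
Conditions: preparative SFC, amylose tris(3,5-dimethylphenylcarbamate) on silica, CO2/2-propanol
Reagents that add atoms: none
Why: Chromatographic resolution on a chiral stationary phase changes no bond; the required enantiomer would be identified by anomalous-dispersion X-ray diffraction of the bromide.

Step 5
Reactants: 9 single-enantiomer α-bromo cycloadduct; 10 methyllithium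
Product: 12 1-[(1R,2S,3R,4S)-3-[(benzyloxy)methyl]-2,4-dimethyl-7-oxabicyclo[2.2.1]hept-5-en-2-yl]ethan-1-one (exo acetyl and endo CH3 at C10; endo CH2OBn at C5), via lithium alkoxide 11 (not isolated)
Conditions: MeLi (1.2 equiv), Et2O, −78 °C, then −78 to 0 °C; aq. NH4Cl at 0 °C; product kept at or below 0 °C and used at once
Reagents that add atoms: methyllithium (10), [Li]C
Why: MeLi adds to the C9 carbonyl and lithium alkoxide 11 expels bromide by a 1,2-shift of C5 from C9 to C10, a quasi-Favorskii (semibenzilic) rearrangement of the kind known for α-halo (4+3) cycloadducts with hydride or organolithium reagents. The five-membered ring C1–C10–C5–C4–O is closed by this shift, an intramolecular backside displacement at C10 by the C9–C5 σ bond through a three-centre bridged transition state, which contracts the oxanone ring to the 7-oxanorbornene. C10 is the new quaternary centre and is set by stereospecific inversion, so bromine on the oxygen-bridge face becomes exo acetyl and endo CH3, while C5 migrates with retention and keeps CH2OBn endo. Because the bromide of 9 is axial in the chair, C10–Br becomes antiperiplanar to C9–C5 only when C9 tips to the oxygen side (boat of the oxanone ring), which is the geometry of the exo-bridged transition state. The step needs contraction to win over epoxide closure, methyl shift and Br/Li exchange. Methyl delivery anti to the axial C–Br bond (the sp2 C2=C3 bridge has no inward hydrogens) puts O– cis to Br so that no epoxide can form, the endo C9 methyl is then pressed against C2=C3 and pushes the ring into the boat, and Li+ can bridge O– and the ring oxygen there.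

Step 6
Reactants: 12 exo-acetyl 7-oxanorbornene
Product: 13 1-[(1R,2S,3R,4S)-3-(hydroxymethyl)-2,4-dimethyl-7-oxabicyclo[2.2.1]heptan-2-yl]ethan-1-one
Conditions: H2 (1 atm), 10% Pd/C, EtOH, 0 °C to rt
Reagents that add atoms: none
Why: Heterogeneous catalytic hydrogenation saturates the strained C2=C3 bond and hydrogenolyses the benzyl ether in one operation, removing both the retro-[4+2] liability of 12 and the metathesis-active ring alkene; no stereocentre is formed.

Step 7
Reactants: 13 hydroxy ketone
Product: 14 keto aldehyde (3-exo-acetyl-1,3-dimethyl-7-oxabicyclo[2.2.1]heptane-2-endo-carbaldehyde; target numbering 1R,4S,5S,10S, geometry as in 13)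
Conditions: Dess–Martin periodinane, NaHCO3, CH2Cl2, 0 °C; used crude
Reagents that add atoms: none
Why: Dess–Martin oxidation of the primary alcohol under buffered conditions should give the aldehyde without epimerising C5; the ketone is inert, and an intramolecular aldol would need a trans-fused five-membered ring on the bicycle.

Step 8
Reactants: 15 (E)-4-methylpent-2-ene
Product: 17 2-[(E)-4-methylpent-2-en-1-yl]-4,4,5,5-tetramethyl-1,3,2-dioxaborolane, via allylpotassium 16 (not isolated)
Conditions: n-BuLi, KOtBu, THF, −78 to −50 °C; then 2-isopropoxy-4,4,5,5-tetramethyl-1,3,2-dioxaborolane, −78 °C; 1 M HCl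
Reagents that add atoms: 2-isopropoxy-4,4,5,5-tetramethyl-1,3,2-dioxaborolane, CC(C)OB1OC(C)(C)C(C)(C)O1
Why: Allylic metalation with the n-BuLi/KOtBu superbase removes a proton from the methyl group, and the E-configured allylpotassium is borylated at its unsubstituted terminus at low temperature, so the E geometry is carried into the allylboronate.

Step 9
Reactants: 14 keto aldehyde; 17 (E)-γ-isopropylallylboronate
Product: 19 homoallylic alcohol (C6–OH and C7–iPr anti; target numbering 1R,4S,5R,6R,7R,10S; C7 bears CH=CH2), via borate ester 18 (not isolated)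
Conditions: 17 (1.5 equiv), (R)-3,3′-bis(2,4,6-triisopropylphenyl)-1,1′-binaphthyl-2,2′-diyl hydrogen phosphate (10 mol%), 4 Å sieves, toluene, −30 to 0 °C; aq. NaHCO3
Reagents that add atoms: boronate 17, CC(C)/C=C/CB1OC(C)(C)C(C)(C)O1
Why: Aldehyde allylboration through a closed chair transition state, catalysed by the chiral phosphoric acid: the E boronate gives the anti C6/C7 relationship, and the (R)-acid, which directs allyl transfer to the Re face of aldehydes, should give 6R, the face that a Felkin–Anh approach anti to C10 also favours; the ketone does not react.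

Step 10
Reactants: 19 homoallylic alcohol; 20 4-methoxybenzoyl chloride
Product: 21 4-methoxybenzoate of 19 (methyl ketone and terminal alkene retained)
Conditions: 20 (2 equiv), Et3N, 4-(dimethylamino)pyridine (0.5 equiv), CH2Cl2, 40 °C
Reagents that add atoms: 4-methoxybenzoyl chloride (20), COc1ccc(cc1)C(Cl)=O
Why: Nucleophilic catalysis by 4-(dimethylamino)pyridine acylates the hindered secondary alcohol with retention at C6 (acyl transfer) and installs the final ester, which also protects C6–O for the remaining steps.

Step 11
Reactants: 21 keto ester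
Product: 23 enol triflate (C10–C(OTf)=CH2), via potassium enolate 22 (not isolated)
Conditions: KN(SiMe3)2, THF, −78 °C; then PhNTf2, −78 to 0 °C
Reagents that add atoms: N-phenylbis(trifluoromethanesulfonimide), O=S(=O)(N(c1ccccc1)S(=O)(=O)C(F)(F)F)C(F)(F)F
Why: Kinetic deprotonation at the only enolisable position (the acetyl methyl; C10 is quaternary) and O-sulfonylation of the enolate give the vinyl triflate (enol triflate formation); the aryl ester has no α-hydrogen.

Step 12
Reactants: 23 enol triflate
Product: 24 diene (exo vinyl on C10; CH=CH2 on C7; anisoate on C6)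
Conditions: Pd(OAc)2 (5 mol%), PPh3 (10 mol%), n-Bu3N, HCO2H, DMF, 60 °C
Reagents that add atoms: none
Why: Palladium-catalysed formate reduction of a vinyl triflate: oxidative addition of zerovalent palladium, formate exchange, loss of CO2 and C–H reductive elimination turn C9 into the vinyl CH, leaving the isolated alkene and the ester untouched.

Step 13
Reactants: 24 diene
Product: 25 8,9-didehydro target (ring B cyclohexene)
Conditions: second-generation Grubbs catalyst (H2IMes)(PCy3)Cl2Ru=CHPh (10 mol%), toluene, 80 °C, high dilution, argon sparge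
Reagents that add atoms: none
Why: Ring-closing metathesis of the 1,7-diene closes six-membered ring B at C8=C9 with loss of ethylene (the carbon from MeLi leaves here); the exo/endo (trans) fusion is already fixed at C5 and C10 and no stereocentre is formed.

Step 14
Reactants: 25 ring B cyclohexene
Product: 26 (1R,4S,5R,6R,7S,10S)-1,4-epoxyeudesman-6-yl 4-methoxybenzoate (target)
Conditions: H2 (1–3 atm), 10% Pd/C, EtOAc, rt
Reagents that add atoms: none
Why: Catalytic hydrogenation of the disubstituted ring alkene makes C8 and C9 CH2 groups, so no stereocentre is created; the aryl ester and bicyclic ether are stable.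

**Compound list**

1 | 1,1-dibromoethane | CC(Br)Br | starting material
2 | 3-(benzyloxy)propanal | O=CCCOCc1ccccc1 | starting material
3 | 1,1-dibromoethyllithium | [Li]C(C)(Br)Br | intermediate
4 | rac-1-(benzyloxy)-4,4-dibromopentan-3-ol | CC(Br)(Br)C(O)CCOCc1ccccc1 | intermediate
5 | 1-(benzyloxy)-4,4-dibromopentan-3-one | CC(Br)(Br)C(=O)CCOCc1ccccc1 | intermediate
6 | 2-methylfuran | Cc1ccco1 | starting material
7 | 1-(benzyloxymethyl)-3-bromo-3-methyl-2-oxidoallyl cation (CH3 and CH2OBn cis to O, Br inside) | C/C(Br)=C(\[O-])[CH+]COCc1ccccc1 | intermediate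
8 | racemic (1S*,2R*,4R*,5R*)-2-[(benzyloxy)methyl]-4-bromo-1,4-dimethyl-8-oxabicyclo[3.2.1]oct-6-en-3-one (both enantiomers) | C[C@]1(Br)C(=O)[C@H](COCc2ccccc2)[C@]3(C)C=C[C@H]1O3.C[C@@]1(Br)C(=O)[C@@H](COCc2ccccc2)[C@@]3(C)C=C[C@@H]1O3 | intermediate
9 | (1S,2R,4R,5R)-2-[(benzyloxy)methyl]-4-bromo-1,4-dimethyl-8-oxabicyclo[3.2.1]oct-6-en-3-one (Br on the oxygen-bridge face) | C[C@]1(Br)C(=O)[C@H](COCc2ccccc2)[C@]3(C)C=C[C@H]1O3 | intermediate
10 | methyllithium | [Li]C | starting material
11 | lithium C9 alkoxide of the MeLi adduct of 9 (O– on the oxygen-bridge face, cis to Br; new CH3 towards C2=C3) | C[C@]1(Br)[C@@](C)([O-])[C@H](COCc2ccccc2)[C@]3(C)C=C[C@H]1O3.[Li+] | intermediate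
12 | 1-[(1R,2S,3R,4S)-3-[(benzyloxy)methyl]-2,4-dimethyl-7-oxabicyclo[2.2.1]hept-5-en-2-yl]ethan-1-one | C[C@@]1(C(C)=O)[C@H]2C=C[C@](C)(O2)[C@H]1COCc3ccccc3 | intermediate
13 | 1-[(1R,2S,3R,4S)-3-(hydroxymethyl)-2,4-dimethyl-7-oxabicyclo[2.2.1]heptan-2-yl]ethan-1-one | C[C@@]1(C(C)=O)[C@H]2CC[C@](C)(O2)[C@H]1CO | intermediate
14 | 3-exo-acetyl-1,3-dimethyl-7-oxabicyclo[2.2.1]heptane-2-endo-carbaldehyde (target numbering 1R,4S,5S,10S) | C[C@@]1(C(C)=O)[C@H]2CC[C@](C)(O2)[C@H]1C=O | intermediate
15 | (E)-4-methylpent-2-ene | C/C=C/C(C)C | starting material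
16 | (E)-4-methylpent-2-en-1-ylpotassium | [K+].[CH2-]/C=C/C(C)C | intermediate
17 | 2-[(E)-4-methylpent-2-en-1-yl]-4,4,5,5-tetramethyl-1,3,2-dioxaborolane | CC(C)/C=C/CB1OC(C)(C)C(C)(C)O1 | intermediate
18 | pinacol borate ester of alcohol 19 | C[C@@]1(C(C)=O)[C@H]2CC[C@](C)(O2)[C@H]1[C@H](OB3OC(C)(C)C(C)(C)O3)[C@H](C(C)C)C=C | intermediate
19 | anti homoallylic alcohol: exo-acetyl bicycle with endo C5–CH(OH)–CH(iPr)–CH=CH2 (target numbering 6R,7R) | C[C@@]1(C(C)=O)[C@H]2CC[C@](C)(O2)[C@H]1[C@H](O)[C@H](C(C)C)C=C | intermediate
20 | 4-methoxybenzoyl chloride | COc1ccc(cc1)C(Cl)=O | starting material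
21 | 4-methoxybenzoate of 19 | C[C@@]1(C(C)=O)[C@H]2CC[C@](C)(O2)[C@H]1[C@H](OC(=O)c3ccc(OC)cc3)[C@H](C(C)C)C=C | intermediate
22 | potassium enolate of 21 (C10–C(O–)=CH2) | C[C@@]1(C(=C)[O-])[C@H]2CC[C@](C)(O2)[C@H]1[C@H](OC(=O)c3ccc(OC)cc3)[C@H](C(C)C)C=C.[K+] | intermediate
23 | enol triflate of 21 (C10–C(OTf)=CH2) | C[C@@]1(C(=C)OS(=O)(=O)C(F)(F)F)[C@H]2CC[C@](C)(O2)[C@H]1[C@H](OC(=O)c3ccc(OC)cc3)[C@H](C(C)C)C=C | intermediate
24 | diene: exo C10 vinyl, C7 vinyl, C6 anisoate | C[C@@]1(C=C)[C@H]2CC[C@](C)(O2)[C@H]1[C@H](OC(=O)c3ccc(OC)cc3)[C@H](C(C)C)C=C | intermediate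
25 | 8,9-didehydro target (target numbering 1R,4S,5R,6R,7R,10S) | COc1ccc(C(=O)O[C@@H]2[C@H](C(C)C)C=C[C@]3(C)[C@H]4CC[C@](C)(O4)[C@@H]23)cc1 | intermediate
26 | (1R,4S,5R,6R,7S,10S)-1,4-epoxyeudesman-6-yl 4-methoxybenzoate | COc1ccc(C(=O)O[C@@H]2[C@H](C(C)C)CC[C@]3(C)[C@H]4CC[C@](C)(O4)[C@@H]23)cc1 | target

**Step count and risks**

Total step count: 14. Longest linear sequence: 13 (steps 1–7 and 9–14; step 8 is a one-step side branch).

Steps most likely to fail:

1. Step 5. The alkoxide may not reach the boat alignment. Methyl addition syn to the C–Br bond would give the trans-diaxial bromohydrin salt, which closes to an epoxide; in the chair the methyl group rather than C5 may migrate; bromine–lithium exchange may give the debrominated enolate. Fallback: setting out from 9, a true Favorskii rearrangement (NaOH, H2O/dioxane, 0 °C to rt) would be used instead of carbonyl addition. Enolisation at C5 and loss of the axial bromide, which is aligned with the enolate π system, should give the cyclopropanone bridging C5–C10 on the oxygen-bridge face; hydroxide opening towards the less substituted carbon C5, with protonation from the exo face, should give (1R,2S,3R,4S)-3-[(benzyloxy)methyl]-2,4-dimethyl-7-oxabicyclo[2.2.1]hept-5-ene-2-carboxylic acid F1. Treatment of F1 with excess MeLi (Et2O, 0 °C, inverse aqueous NH4Cl quench) converts the acid into the methyl ketone, and the route is rejoined at 12.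

2. Step 3. Regiocontrol (bridgehead methyl next to C10) or facial control (bromide equatorial) may be lost, a stepwise path may end in Friedel–Crafts-type substitution of 2-methylfuran, or the base may cause loss of benzyl alcohol or Favorskii cleavage of the dibromo ketone. Fallback: setting out from 5, bromination at its only enolisable position (Br2, AcOH/CH2Cl2, 0 °C) gives 1-(benzyloxy)-2,4,4-tribromopentan-3-one F2. Reductive, base-free generation of the bromo-oxyallyl species as its zinc-bound cation (Zn dust, B(OEt)3, THF, 2-methylfuran, rt), the classic polybromo ketone entry to α-bromo oxabicyclic ketones, then gives the cycloadduct, and the route is rejoined at 8.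

3. Step 13. The closure must build a trans (exo/endo) fused cyclohexene on the rigid 7-oxanorbornane, with a large torsion at C5–C10, from two hindered alkenes; the reversible metathesis may stall at the open diene or give oligomers. Fallback: setting out from 24, ozonolysis (O3, CH2Cl2, −78 °C; PPh3) cleaves both terminal alkenes to the C8,C9-dialdehyde F3. Intramolecular McMurry coupling with low-valent titanium (TiCl3, Zn(Cu), DME, reflux, slow addition), an irreversible deoxygenative carbonyl coupling, forms C8=C9 directly, and the route is rejoined at 25.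

Further compounds
F1 | step 5 | (1R,2S,3R,4S)-3-[(benzyloxy)methyl]-2,4-dimethyl-7-oxabicyclo[2.2.1]hept-5-ene-2-carboxylic acid | C[C@@]1(C(=O)O)[C@H]2C=C[C@](C)(O2)[C@H]1COCc3ccccc3
F2 | step 3 | 1-(benzyloxy)-2,4,4-tribromopentan-3-one (racemic) | CC(Br)(Br)C(=O)C(Br)COCc1ccccc1
F3 | step 13 | dialdehyde from 24 (C10–CHO exo, C7–CHO, C6 anisoate) | C[C@@]1(C=O)[C@H]2CC[C@](C)(O2)[C@H]1[C@H](OC(=O)c3ccc(OC)cc3)[C@H](C(C)C)C=O
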